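**Retrosynthetic overview**

1. Feature: in the bicyclo[3.3.1]nonane core (C1 and C5 bridgeheads, ring A = C1–C5 plus C9, ring B = C5–C9 plus C1), C3 is the β-carbon of the C2 carbonyl unit and C4 is a methylene on quaternary C5. The C3–C4 bond of ring A is therefore cut back to a C4 ketyl (formyl on C5) and an acrylate on C1, held 1,3-diaxial on ring B across the C9 ketone.
2. Target ⇐ C2 ester/C9 ketone 24 (hydride to C9 from the ring A side, C9 acetate, both CH2OH to CHO) ⇐ hydroxy ester 22 (dehydration, conjugation) ⇐ keto aldehyde 21 by SmI2 closure of ring A, the last ring formed.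
3. 21 ⇐ ring B ketone: the C1 quaternary centre from a pyruvate aldol/dehydration and hydroxymethylation of the dienolate anti to the C8 side chain; the C5 quaternary centre from reductive hydroxymethylation of enone 8.
4. Enone 8 (ring B, formed first) ⇐ amine-catalysed Michael addition/aldol condensation of tert-butyl 3-oxopentanoate 5 with enal 4, which is (R)-citronellal 1 plus one carbon.

Key step: step 12

Remark on the chemistry: 22 is drawn with the C4 hydroxyl syn to the C9 carbonyl and the C2 ester equatorial, the expected outcome; both centres are erased in steps 13 and 14, so their epimers would be carried on in the same way.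

**Route**

Step 1
Reactants: 1 (R)-citronellal
Product: 3 (4R)-4,8-dimethylnon-7-enal, via enol ether 2 (not isolated)
Conditions: MeOCH2PPh3Cl, KOt-Bu, THF, 0 °C; then 1 M aq. HCl, THF, rt
Reagents that add atoms: (methoxymethyl)triphenylphosphonium chloride, COC[P+](c1ccccc1)(c1ccccc1)c1ccccc1.[Cl-]; water, O
Why: Wittig methoxymethylenation followed by acid hydrolysis of the enol ether is the standard one-carbon homologation of an aldehyde, and the stereocentre of citronellal (later C1′) is not enolisable and stays untouched.

Step 2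
Reactants: 3 (4R)-4,8-dimethylnon-7-enal
Product: 4 (2E,4R)-4,8-dimethylnona-2,7-dienal
Conditions: IBX (1.3 equiv), DMSO, 65 °C
Reagents that add atoms: none
Why: IBX dehydrogenation of a saturated aldehyde should give the (E)-enal, and with a limited amount of oxidant the γ-stereocentre is not drawn into a dienol.

Step 3
Reactants: 4 (2E,4R)-4,8-dimethylnona-2,7-dienal; 5 tert-butyl 3-oxopentanoate
Product: 8 (5R)-2-methyl-5-[(2R)-6-methylhept-5-en-2-yl]cyclohex-2-en-1-one, via Michael adduct 6 (not isolated), via cyclohexenone tert-butyl ester 7 (not isolated)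
Conditions: (S)-α,α-diphenylprolinol trimethylsilyl ether (10 mol %), PhCO2H (10 mol %), toluene, rt; then TsOH·H2O (20 mol %), toluene, 80 °C
Reagents that add atoms: none
Why: Iminium-ion Michael addition of the β-keto ester takes place on the face of the enal β-carbon remote from the CPh2OSiMe3 group of the (S)-catalyst and so sets C8 under catalyst control, after which acid drives the intramolecular aldol condensation of the ethyl ketone CH2 onto the aldehyde and the loss of isobutene and CO2 from the tert-butyl β-keto ester (Robinson-type annulation).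

Step 4
Reactants: 8 (5R)-2-methyl-5-[(2R)-6-methylhept-5-en-2-yl]cyclohex-2-en-1-one
Product: 10 (2R,5R)-2-(hydroxymethyl)-2-methyl-5-[(2R)-6-methylhept-5-en-2-yl]cyclohexan-1-one (CH2OH on C5 cis to the C8 side chain), via lithium enolate 9 (not isolated)
Conditions: LiBH(s-Bu)3, THF, −78 °C; then CH2O (gas, from cracked paraformaldehyde), −78 °C; aq. NH4Cl
Reagents that add atoms: formaldehyde, C=O
Why: Conjugate hydride addition gives the C5=C9 lithium enolate regiospecifically, and its aldol addition to formaldehyde (reductive aldol) should occur by axial attack on the half-chair that keeps the C8 side chain equatorial, which places the new CH2OH cis to that chain.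

Step 5
Reactants: 10 hydroxymethyl ketone
Product: 11 triethylsilyl ether of 10
Conditions: Et3SiCl, imidazole, CH2Cl2, 0 °C
Reagents that add atoms: chlorotriethylsilane, CC[Si](Cl)(CC)CC
Why: Standard silylation of the primary alcohol masks the β-hydroxy ketone against retro-aldol cleavage in the enolate chemistry that follows.

Step 6
Reactants: 11 triethylsilyl ether; 12 methyl pyruvate
Product: 14 methyl 2-hydroxy-2-(ring B C1-yl)propanoate (aldol adduct; mixture at C1 and at the carbinol carbon), via lithium enolate 13 (not isolated)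
Conditions: LiN(i-Pr)2, THF, −78 °C; methyl pyruvate, −78 °C; AcOH, −78 °C
Reagents that add atoms: none
Why: With C5 quaternary, C1 is the only enolisable position, and the lithium enolate adds to the ketone carbonyl of methyl pyruvate (aldol addition); the two new centres are removed in steps 7 and 8.

Step 7
Reactants: 14 aldol adduct
Product: 16 methyl 2-(ring B C1-ylidene)propanoate (C1=C2 alkylidene; E/Z mixture), via tertiary mesylate 15 (not isolated)
Conditions: MsCl, Et3N (4 equiv), DMAP (cat.), CH2Cl2, 0 °C → rt
Reagents that add atoms: none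
Why: Sulfene mesylation of the tertiary alcohol and E1cB loss of methanesulfonate through the C9 enolate should give the conjugated alkylidene, and any deconjugated (acrylate) isomer would give the same dienolate in step 8.

Step 8
Reactants: 16 alkylidene keto ester
Product: 18 methyl 2-[C1-(hydroxymethyl) ring B ketone]acrylate (CH2OH trans and acrylate cis to the C8 side chain), via lithium dienolate 17 (not isolated)
Conditions: LiN(SiMe3)2, THF, −78 °C; CH2O (gas), −78 °C; AcOH, −78 °C
Reagents that add atoms: formaldehyde, C=O
Why: The C2 methyl hydrogens are the most acidic in 16 (C5 is quaternary), so the base forms the cross-conjugated lithium dienolate, which should react with formaldehyde at the α-carbon C1 (deconjugative α-hydroxymethylation) on the face anti to the C8 side chain.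

Step 9
Reactants: 18 hydroxymethyl acrylate
Product: 19 tert-butyldimethylsilyl ether of 18
Conditions: t-BuMe2SiOTf, 2,6-lutidine, CH2Cl2, −78 °C
Reagents that add atoms: tert-butyldimethylsilyl trifluoromethanesulfonate, CC(C)(C)[Si](C)(C)OS(=O)(=O)C(F)(F)F
Why: Silylation with the silyl triflate is fast at low temperature and forestalls retro-aldol cleavage and lactonisation onto the acrylate ester; the ketone has no α-hydrogen and cannot form a silyl enol ether.

Step 10
Reactants: 19 bis-silyl ether
Product: 20 C5 primary alcohol (triethylsilyl group removed)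
Conditions: PPTS (0.2 equiv), MeOH/CH2Cl2 1:1, 0 °C
Reagents that add atoms: none
Why: Acid-catalysed methanolysis removes a primary triethylsilyl ether much faster than a primary tert-butyldimethylsilyl ether (selective desilylation).

Step 11
Reactants: 20 primary alcohol
Product: 21 keto aldehyde (ring B C9 ketone; acrylate and CH2OSiMe2t-Bu on C1; formyl and methyl on C5)
Conditions: Dess–Martin periodinane, CH2Cl2, rt
Reagents that add atoms: none
Why: Dess–Martin oxidation under neutral conditions should give the non-enolisable β-keto aldehyde without touching the acrylate or the trisubstituted alkene.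

Step 12
Reactants: 21 keto aldehyde
Product: 22 methyl 4-hydroxy-9-oxobicyclo[3.3.1]nonane-2-carboxylate core (C4–OH syn to the C9 carbonyl, C2 ester equatorial; substituents on C1, C5 and C8 as in 21)
Conditions: SmI2 (2.5 equiv, 0.1 M in THF), t-BuOH (2 equiv), THF, −78 → −20 °C; aq. NH4Cl
Reagents that add atoms: none
Why: SmI2 transfers one electron to the formyl group on C5 (the C9 ketone, between two quaternary carbons, is reduced far more slowly), the samarium-bound ketyl carbon C4 adds to the unsubstituted acrylate carbon C3, the resulting C2 radical takes a second electron, and the trivalent samarium enolate is protonated by t-BuOH. The closest known reaction type is the SmI2 ketyl–olefin cyclisation onto α,β-unsaturated esters, here in the less common endo sense on a 2-substituted acrylate. Ring A closes 6-endo-trig with respect to the alkene, the 5-exo attack at ester-bearing C2 being disfavoured by radical polarity and by the fully substituted centre it would create next to C1. C4 is expected with the hydroxyl syn to the C9 carbonyl because trivalent samarium bridges the ketyl oxygen and the ketone oxygen, and C2 with the ester equatorial because the enolate is protonated from the open exo face of ring A; both centres are removed in steps 13 and 14. The step needs chemoselectivity (aldehyde before ketone and acrylate) and regioselectivity (C3 before C2), and the 1,3-diaxial placement of formyl and acrylate on ring B, fixed by the equatorial C8 side chain, brings C4 next to C3 and secures both.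

Step 13
Reactants: 22 hydroxy ester
Product: 23 methyl 9-oxobicyclo[3.3.1]non-3-ene-2-carboxylate core (C3=C4)
Conditions: Burgess reagent (MeO2C–N⁻–SO2–N⁺Et3, 2 equiv), toluene, 70 °C
Reagents that add atoms: none
Why: The Burgess reagent converts the secondary alcohol into a sulfamate that loses the syn (exo) hydrogen on C3 in a thermal cyclic elimination (syn dehydration), so no base meets the β-hydroxy ketone and no enolate forms at C2.

Step 14
Reactants: 23 β,γ-unsaturated ester
Product: 24 methyl 9-oxobicyclo[3.3.1]non-2-ene-2-carboxylate core (C2=C3)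
Conditions: DBU (0.5 equiv), toluene, 80 °C
Reagents that add atoms: none
Why: DBU removes the allylic C2 hydrogen α to the ester and reprotonation at C4 moves the double bond into conjugation (base-mediated alkene isomerisation), the trisubstituted conjugated ester being the more stable isomer.

Step 15
Reactants: 24 conjugated keto ester
Product: 25 diol (C2–CH2OH and C9–OH on the ring B side of C9; C1–CH2OSiMe2t-Bu kept)
Conditions: i-Bu2AlH (5 equiv), CH2Cl2, −78 → 0 °C; aq. KNaC4H4O6
Reagents that add atoms: none
Why: i-Bu2AlH reduces the conjugated ester to the allylic alcohol (1,2-reduction) and the C9 ketone to the alcohol, and hydride should reach C9 from the ring A side (one axial hydrogen on C4, trigonal C2) rather than the ring B side (axial hydrogens on C6 and C8), which puts the hydroxyl on the ring B side as in the target.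

Step 16
Reactants: 25 diol
Product: 26 bis(tert-butyldimethylsilyl) ether with free C9–OH
Conditions: t-BuMe2SiCl (1.2 equiv), imidazole, CH2Cl2, 0 °C
Reagents that add atoms: tert-butyldimethylsilyl chloride, CC(C)(C)[Si](C)(C)Cl
Why: The primary allylic alcohol is silylated much faster than the secondary C9 alcohol flanked by two quaternary carbons (selective protection).

Step 17
Reactants: 26 C9 alcohol
Product: 27 C9 acetate
Conditions: Ac2O, DMAP, Et3N, CH2Cl2, 40 °C
Reagents that add atoms: acetic anhydride, CC(=O)OC(C)=O
Why: DMAP-catalysed acylation should acetylate even the hindered C9 alcohol with retention while both primary hydroxyls are masked.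

Step 18
Reactants: 27 acetate bis-silyl ether
Product: 28 diol acetate (C1–CH2OH and C2–CH2OH)
Conditions: HF·pyridine, THF/pyridine, 0 °C → rt
Reagents that add atoms: none
Why: Buffered HF cleaves both primary silyl ethers (fluoride-mediated desilylation) under slightly acidic conditions that should not cause acetyl migration from C9.

Step 19
Reactants: 28 diol acetate
Product: 29 CNP0299929.2 (target)
Conditions: (COCl)2, DMSO, CH2Cl2, −78 °C; Et3N, −78 → 0 °C
Reagents that add atoms: none
Why: Swern oxidation activates both primary alcohols before base is added and so should convert the 1,4-diol into the dialdehyde without lactol or lactone formation; C1 is quaternary and C2 trigonal, so no centre can epimerise, and the acetate is inert.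

**Compound list**

1 | (R)-citronellal | C[C@H](CCC=C(C)C)CC=O | starting material
2 | (4R)-1-methoxy-4,8-dimethylnona-1,7-diene (E/Z enol ether) | C[C@H](CCC=C(C)C)CC=COC | intermediate
3 | (4R)-4,8-dimethylnon-7-enal | C[C@H](CCC=C(C)C)CCC=O | intermediate
4 | (2E,4R)-4,8-dimethylnona-2,7-dienal | C[C@H](CCC=C(C)C)/C=C/C=O | intermediate
5 | tert-butyl 3-oxopentanoate | CCC(=O)CC(=O)OC(C)(C)C | starting material
6 | tert-butyl 3-[(2R)-6-methylhept-5-en-2-yl]-5-oxo-2-propanoylpentanoate (C3 as C8 of 8; C2 epimers) | CCC(=O)C(C(=O)OC(C)(C)C)[C@@H](CC=O)[C@H](C)CCC=C(C)C | intermediate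
7 | tert-butyl 3-methyl-6-[(2R)-6-methylhept-5-en-2-yl]-2-oxocyclohex-3-ene-1-carboxylate (C6 as C8 of 8; C1 epimers) | CC1=CC[C@@H]([C@H](C)CCC=C(C)C)C(C(=O)OC(C)(C)C)C1=O | intermediate
8 | (5R)-2-methyl-5-[(2R)-6-methylhept-5-en-2-yl]cyclohex-2-en-1-one | CC1=CC[C@@H]([C@H](C)CCC=C(C)C)CC1=O | intermediate
9 | lithium enolate of the 1,4-reduced enone (C5=C9) | [Li]OC1=C(C)CC[C@@H]([C@H](C)CCC=C(C)C)C1 | intermediate
10 | (2R,5R)-2-(hydroxymethyl)-2-methyl-5-[(2R)-6-methylhept-5-en-2-yl]cyclohexan-1-one | OC[C@@]1(C)CC[C@@H]([C@H](C)CCC=C(C)C)CC1=O | intermediate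
11 | triethylsilyl ether of 10 | CC[Si](CC)(CC)OC[C@@]1(C)CC[C@@H]([C@H](C)CCC=C(C)C)CC1=O | intermediate
12 | methyl pyruvate | CC(=O)C(=O)OC | starting material
13 | lithium enolate of 11 (C1=C9) | [Li]OC1=C[C@H]([C@H](C)CCC=C(C)C)CC[C@]1(C)CO[Si](CC)(CC)CC | intermediate
14 | pyruvate aldol adduct of 11 at C1 (tertiary alcohol; epimers at C1 and the carbinol carbon) | COC(=O)C(C)(O)C1[C@H]([C@H](C)CCC=C(C)C)CC[C@](C)(CO[Si](CC)(CC)CC)C1=O | intermediate
15 | tertiary methanesulfonate of 14 | COC(=O)C(C)(OS(C)(=O)=O)C1[C@H]([C@H](C)CCC=C(C)C)CC[C@](C)(CO[Si](CC)(CC)CC)C1=O | intermediate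
16 | methyl 2-(ring B C1-ylidene)propanoate (E/Z) | COC(=O)C(C)=C1[C@H]([C@H](C)CCC=C(C)C)CC[C@](C)(CO[Si](CC)(CC)CC)C1=O | intermediate
17 | lithium dienolate of 16 (C9(OLi)=C1–C2(CO2Me)=C3H2) | COC(=O)C(=C)C=1[C@H]([C@H](C)CCC=C(C)C)CC[C@](C)(CO[Si](CC)(CC)CC)C=1O[Li] | intermediate
18 | C1-hydroxymethyl C1-acrylate ketone (CH2OH trans, acrylate cis to the C8 side chain) | C=C(C(=O)OC)[C@]1(CO)[C@H]([C@H](C)CCC=C(C)C)CC[C@](C)(CO[Si](CC)(CC)CC)C1=O | intermediate
19 | tert-butyldimethylsilyl ether of 18 | C=C(C(=O)OC)[C@]1(CO[Si](C)(C)C(C)(C)C)[C@H]([C@H](C)CCC=C(C)C)CC[C@](C)(CO[Si](CC)(CC)CC)C1=O | intermediate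
20 | C5 primary alcohol | C=C(C(=O)OC)[C@]1(CO[Si](C)(C)C(C)(C)C)[C@H]([C@H](C)CCC=C(C)C)CC[C@](C)(CO)C1=O | intermediate
21 | keto aldehyde, precursor of the key step | C=C(C(=O)OC)[C@]1(CO[Si](C)(C)C(C)(C)C)[C@H]([C@H](C)CCC=C(C)C)CC[C@](C)(C=O)C1=O | intermediate
22 | bicyclic 4-hydroxy C2 ester, product of the key step | O=C1[C@@]2(C)[C@@H](O)C[C@H](C(=O)OC)[C@]1(CO[Si](C)(C)C(C)(C)C)[C@H]([C@H](C)CCC=C(C)C)CC2 | intermediate
23 | bicyclic C3=C4 ester | O=C1[C@@]2(C)C=C[C@H](C(=O)OC)[C@]1(CO[Si](C)(C)C(C)(C)C)[C@H]([C@H](C)CCC=C(C)C)CC2 | intermediate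
24 | bicyclic C2=C3 conjugated ester with C9 ketone | O=C1[C@@]2(C)CC=C(C(=O)OC)[C@]1(CO[Si](C)(C)C(C)(C)C)[C@H]([C@H](C)CCC=C(C)C)CC2 | intermediate
25 | diol (C2–CH2OH, C9–OH) | O[C@@H]1[C@@]2(C)CC=C(CO)[C@]1(CO[Si](C)(C)C(C)(C)C)[C@H]([C@H](C)CCC=C(C)C)CC2 | intermediate
26 | bis-silyl ether with free C9–OH | O[C@@H]1[C@@]2(C)CC=C(CO[Si](C)(C)C(C)(C)C)[C@]1(CO[Si](C)(C)C(C)(C)C)[C@H]([C@H](C)CCC=C(C)C)CC2 | intermediate
27 | C9 acetate bis-silyl ether | CC(=O)O[C@@H]1[C@@]2(C)CC=C(CO[Si](C)(C)C(C)(C)C)[C@]1(CO[Si](C)(C)C(C)(C)C)[C@H]([C@H](C)CCC=C(C)C)CC2 | intermediate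
28 | C9 acetate diol | CC(=O)O[C@@H]1[C@@]2(C)CC=C(CO)[C@]1(CO)[C@H]([C@H](C)CCC=C(C)C)CC2 | intermediate
29 | CNP0299929.2: 9-acetoxy-5-methyl-8-[(2R)-6-methylhept-5-en-2-yl]bicyclo[3.3.1]non-2-ene-1,2-dicarbaldehyde (acetoxy on the ring B side of C9, side chain equatorial on ring B) | CC(=O)O[C@@H]1[C@@]2(C)CC=C(C=O)[C@]1(C=O)[C@H]([C@H](C)CCC=C(C)C)CC2 | target

**Count and risks**

Total step count: 19. Longest linear sequence: 19 steps, from (R)-citronellal 1.

Steps most likely to fail:

1. Step 12 (key step). After electron transfer the ketyl may follow other paths than 6-endo addition: pinacol-type closure onto the C9 carbonyl, reduction to the primary alcohol 20 before it cyclises, reduction of the acrylate, or retro-aldol opening of the samarium alkoxide of 22. The fallback closes ring A at the C2=C3 bond by ring-closing metathesis. It sets out from 8: reductive allylation (LiBH(s-Bu)3, THF, −78 °C; then allyl bromide) should give the 2-allyl-2-methyl ketone F1 with the allyl group cis to the side chain, again by axial alkylation. F1 is taken through the conditions of steps 6 to 9 to give the pyruvate aldol adduct F2, the alkylidene F3, the hydroxymethyl acrylate F4 and its silyl ether F5. Second-generation Hoveyda–Grubbs catalyst (toluene, 80 °C) should then join the acrylate and allyl termini with loss of ethylene and give 24, where the route is rejoined.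

2. Step 8. Formaldehyde may attack the terminal dienolate carbon C3 instead of C1, the aldol may reverse on warming, the new alkoxide may lactonise onto the acrylate ester, and base may erode the C8 configuration by removing the C8 hydrogen of 16. The fallback sets out from 14 and avoids any dienolate. Silylation (Me3SiOTf, Et3N, CH2Cl2) should give the bis-silyl compound F6, a simple C1=C9 silyl enol ether with the tertiary alcohol also silylated. Hydroxymethylation with aqueous formaldehyde and Sc(OTf)3 (Mukaiyama-type aldol, attack anti to the C8 side chain) should give the diol F7 after loss of the silyl groups. Selective silylation of its primary alcohol (t-BuMe2SiCl, imidazole) gives F8. Dehydration of the tertiary alcohol with the Burgess reagent can then only go toward the methyl group, because C1 is now quaternary, and gives 19.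

3. Step 13. The syn elimination may be slow in the rigid bicycle, or ionisation at neopentyl C4 may lead to a 1,2-shift instead of the alkene. The fallback sets out from 22: Dess–Martin oxidation gives the 4,9-diketone F9. KN(SiMe3)2 and PhNTf2 should give the C3=C4 enol triflate F10, since C5 is quaternary and the C4 ketone can only enolise toward C3. Reduction with Pd(OAc)2, PPh3, Et3N and HCO2H in DMF (formate reduction by way of zerovalent palladium) gives 23.

**Further compounds**

F1 | step 12 | 2-allyl-2-methyl-5-[(2R)-6-methylhept-5-en-2-yl]cyclohexan-1-one (allyl on C5 cis to the side chain) | C=CC[C@@]1(C)CC[C@@H]([C@H](C)CCC=C(C)C)CC1=O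
F2 | step 12 | pyruvate aldol adduct of F1 at C1 | COC(=O)C(C)(O)C1[C@H]([C@H](C)CCC=C(C)C)CC[C@](C)(CC=C)C1=O
F3 | step 12 | methyl 2-(C1-ylidene)propanoate of the allyl series | COC(=O)C(C)=C1[C@H]([C@H](C)CCC=C(C)C)CC[C@](C)(CC=C)C1=O
F4 | step 12 | C1-hydroxymethyl C1-acrylate ketone of the allyl series | C=C(C(=O)OC)[C@]1(CO)[C@H]([C@H](C)CCC=C(C)C)CC[C@](C)(CC=C)C1=O
F5 | step 12 | tert-butyldimethylsilyl ether of F4 (metathesis substrate) | C=C(C(=O)OC)[C@]1(CO[Si](C)(C)C(C)(C)C)[C@H]([C@H](C)CCC=C(C)C)CC[C@](C)(CC=C)C1=O
F6 | step 8 | trimethylsilyl enol ether (C1=C9) of 14 with the tertiary alcohol silylated | COC(=O)C(C)(O[Si](C)(C)C)C=1[C@H]([C@H](C)CCC=C(C)C)CC[C@](C)(CO[Si](CC)(CC)CC)C=1O[Si](C)(C)C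
F7 | step 8 | C1-hydroxymethyl ketone with the tertiary α-hydroxy ester on C1 (diol) | COC(=O)C(C)(O)[C@]1(CO)[C@H]([C@H](C)CCC=C(C)C)CC[C@](C)(CO[Si](CC)(CC)CC)C1=O
F8 | step 8 | primary tert-butyldimethylsilyl ether of F7 | COC(=O)C(C)(O)[C@]1(CO[Si](C)(C)C(C)(C)C)[C@H]([C@H](C)CCC=C(C)C)CC[C@](C)(CO[Si](CC)(CC)CC)C1=O
F9 | step 13 | bicyclic 4,9-diketone C2 ester | O=C1[C@@]2(C)C(=O)C[C@H](C(=O)OC)[C@]1(CO[Si](C)(C)C(C)(C)C)[C@H]([C@H](C)CCC=C(C)C)CC2
F10 | step 13 | C3=C4 enol trifluoromethanesulfonate of F9 | O=C1[C@@]2(C)C(OS(=O)(=O)C(F)(F)F)=C[C@H](C(=O)OC)[C@]1(CO[Si](C)(C)C(C)(C)C)[C@H]([C@H](C)CCC=C(C)C)CC2
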